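## Retrosynthetic overview

1. Target ⇐ PMB removal, double tigloylation (O6, O10), C10–OH-directed epoxidation of C8=C9 and C4–OH-directed reduction of the C6 ketone ⇐ cis-fused hydroazulenone 21.
2. Seven-membered ring ⇐ ring-closing metathesis at C8=C9 ⇐ methallyl Grignard opening of a γ-lactone (C6 carbonyl bound to O10) fused to the cyclopentane.
3. Five-membered ring, bonds C2–C3 and C4–C5 in one operation ⇐ Lewis-acid formal [3+2] cycloaddition of donor–acceptor cyclopropane 13 with the trimethylsilyl enol ether of 3-methylbutan-2-one. Enabling feature: quaternary C1 lies between C2 (oxygen-bearing, donor) and C5 (α to oxygenated C6, acceptor), so C2–C1–C5 is a masked 1,3-dipole that can be stored as the cyclopropane C1–C2–C5. C3–C4 with its tertiary carbinol is the enol of isopropyl methyl ketone, and the cis relation of C6 and C10 on C5/C1 lets a γ-lactone O10–C6 act as a temporary ring.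
4. Cyclopropane 13 ⇐ intramolecular cyclopropanation of the diazoacetate of (S,Z)-dienol 10 ⇐ cis-β-alkoxyvinyllithium + acrolein, then lipase resolution (C10).
5. Ring order: cyclopropane and γ-lactone (both temporary) → cyclopentane → cycloheptene → epoxide.

Key step: step 8

Remark: the SMILES is read as a cis-fused daucane (H-5 and the C1 methyl on the same, β, face) with 2β-OH, 4α-OH/4β-isopropyl, 6β- and 10α-tigloyloxy groups and an 8α,9α-epoxide; daucane locants (C1 angular carbon, C2–C4 rest of the five-membered ring, C5 ring-fusion CH, C6–C10 seven-membered ring) are used for all intermediates.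

## Route

Step 1
Reactants: 1 4-methoxybenzyl alcohol; 2 trichloroethylene
Product: 5 4-methoxybenzyl prop-1-ynyl ether, via dichlorovinyl ether 3 (not isolated), via lithium alkynyl ether 4 (not isolated)
Conditions: KH, THF, 0 °C → rt; n-BuLi (2.3 equiv), −78 → −40 °C; MeI, DMPU, −78 → 0 °C; kept cold
Reagents that add atoms: iodomethane, CI
Why: Ynol ether synthesis from trichloroethylene, in which the alkoxide adds to dichloroacetylene formed in situ, n-BuLi converts the dichlorovinyl ether into the lithium alkynyl ether by dehydrochlorination and chlorine–lithium exchange, and C-methylation gives the propynyl ether, which is kept below room temperature because benzylic ynol ethers rearrange on heating.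

Step 2
Reactants: 5 4-methoxybenzyl prop-1-ynyl ether
Product: 6 (Z)-tributyl{1-[(4-methoxybenzyl)oxy]prop-1-en-2-yl}stannane
Conditions: Bu3SnH, Et3B (0.1 equiv), air, toluene, −20 → 0 °C
Reagents that add atoms: tributyltin hydride, CCCC[SnH](CCCC)CCCC
Why: Radical-chain hydrostannation in which the stannyl radical should add to the alkyne carbon remote from oxygen and the bent α-alkoxyvinyl radical should take hydrogen anti to tin, so that kinetic anti addition at low temperature places tin cis to oxygen, as in the radical hydrostannation of ethoxyethyne.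

Step 3
Reactants: 6 (Z)-stannane; 7 acrolein
Product: 9 racemic (Z)-1-[(4-methoxybenzyl)oxy]-2-methylpenta-1,4-dien-3-ol, via vinyllithium 8 (not isolated)
Conditions: n-BuLi, THF, −78 °C; 7, −78 °C; H2O quench; Et3N-deactivated silica
Reagents that add atoms: none
Why: Tin–lithium exchange with retention of alkene geometry gives the oxygen-chelated cis-β-alkoxyvinyllithium, which is configurationally stable at −78 °C and undergoes 1,2-addition to acrolein.

Step 4
Reactants: 9 racemic dienol
Product: 10 (3S,1Z)-1-[(4-methoxybenzyl)oxy]-2-methylpenta-1,4-dien-3-ol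
Conditions: Candida antarctica lipase B (immobilised), vinyl acetate, MTBE, 30 °C, run to just past half conversion; chromatography
Reagents that add atoms: none
Why: Lipase-catalysed kinetic resolution by enantioselective acylation, in which (vinyl as the medium group, the trisubstituted alkenyl group as the large group) the (R)-alcohol should be acetylated and the (S)-alcohol recovered, which sets C10, the centre from which all others are derived.

Step 5
Reactants: 10 (S)-dienol
Product: 12 (3S,1Z)-1-[(4-methoxybenzyl)oxy]-2-methylpenta-1,4-dien-3-yl diazoacetate, via bromoacetate 11 (not isolated)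
Conditions: BrCH2COBr, pyridine, CH2Cl2, −40 → 0 °C; then THF, TsNHNHTs, DBU, 0 °C
Reagents that add atoms: bromoacetyl bromide, BrCC(Br)=O; N,N'-ditosylhydrazine, Cc1ccc(cc1)S(=O)(=O)NNS(=O)(=O)c1ccc(C)cc1
Why: O-acylation followed by N-alkylation of the ditosylhydrazine and base-induced loss of two sulfinate groups is a standard mild diazoacetate synthesis that avoids acid, which would ionise the doubly allylic C10–O bond.

Step 6
Reactants: 12 diazoacetate
Product: 13 6-endo-[(4-methoxybenzyl)oxy]-5-methyl-4-exo-vinyl-3-oxabicyclo[3.1.0]hexan-2-one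
Conditions: Rh2(5R-MEPY)4 (1 mol%), CH2Cl2, 40 °C, slow addition of 12
Reagents that add atoms: none
Why: Intramolecular cyclopropanation of an allylic diazoacetate by a dirhodium carboxamidate carbenoid, which should prefer the electron-rich enol ether over the vinyl group; the O10 tether must lie over the attacked face and A(1,3) strain with the cis PMB-oxy group holds H-10 in the alkene plane, so the vinyl group ends exo (cis to the C1 methyl), the PMB-oxy group endo, and C1, C2 and C5 follow from C10, a preference that the (5R)-catalyst is expected to reinforce (matched case).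

Step 7
Reactants: 14 3-methylbutan-2-one
Product: 16 3-methyl-2-(trimethylsilyloxy)but-1-ene, via lithium enolate 15 (not isolated)
Conditions: LDA, THF, −78 °C; TMSCl, −78 °C → rt; distillation
Reagents that add atoms: chlorotrimethylsilane, C[Si](C)(C)Cl
Why: Kinetic deprotonation at the methyl group and O-silylation give the less substituted enol silane.

Step 8
Reactants: 13 cyclopropane-fused lactone; 16 enol silane
Product: 18 6-hydroxy-6-isopropyl-4-[(4-methoxybenzyl)oxy]-3a-methyl-3-vinylhexahydro-1H-cyclopenta[c]furan-1-one (2β-OPMB; 4α-OH; 5β-H; 10β-vinyl in daucane locants), via trimethylsilyl ether 17 (not isolated)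
Conditions: SnCl4 (1.1 equiv), 16 (3 equiv), CH2Cl2, −78 → −40 °C; then 1 M HCl, THF, 0 °C
Reagents that add atoms: none
Why: SnCl4 binds the lactone carbonyl and, pushed by the ether oxygen on C2, the C2–C5 cyclopropane bond heterolyses to a tin lactone enolate (C5) and a benzyloxycarbenium ion (C2); the CH2 terminus of 16 adds to C2 (Mukaiyama type) and the silyloxycarbenium ion formed at C4 is captured by the enolate carbon C5, which is the known Lewis-acid formal [3+2] cycloaddition of 2-alkoxycyclopropyl carbonyl compounds with enol silyl ethers. The cyclopentane closes in a 5-(enolexo)-exo-trig aldol mode. C5 is controlled by the lactone ring, because the new C4–C5 bond can only form on the face that already carries C2, so the ring fusion is cis with H-5 on the face of the C1 methyl. C4 is controlled by a closed, metal-bridged transition state that puts its oxygen cis to the lactone carbonyl carbon and the isopropyl group on the convex face. C2 is controlled by a compact charge-paired approach of 16 from the side of C5 with the PMB-oxy group on the convex face beside the small C1 methyl and away from the lactone ring, which gives the 2β-ether. The step needs cleavage of C2–C5 only (secured by the push–pull substitution, since C5 alone carries the acceptor), attack through the unhindered CH2 carbon of 16, and facial selectivity at C2, which is the least certain of these.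

Step 9
Reactants: 18 hydroxy lactone; 19 2-methylallylmagnesium chloride
Product: 20 1-[2-hydroxy-2-isopropyl-5-(1-hydroxyprop-2-enyl)-4-[(4-methoxybenzyl)oxy]-5-methylcyclopentyl]-3-methylbut-3-en-1-one (2β-OPMB; 4α-OH; 5β-H; 10α-OH)
Conditions: 19 (2.5 equiv), THF, −78 °C; sat. NH4Cl at −78 °C
Reagents that add atoms: none
Why: Mono-addition of an allylic Grignard reagent to a γ-lactone, whose magnesium lactolate is stable at −78 °C and collapses only on work-up, gives the β,γ-unsaturated ketone and frees the C10 hydroxyl, the first equivalent being consumed by the tertiary alcohol and the product equilibrating with its five-membered lactol.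

Step 10
Reactants: 20 hydroxy ketone diene
Product: 21 3,8-dihydroxy-3-isopropyl-1-[(4-methoxybenzyl)oxy]-6,8a-dimethyl-1,2,3,3a,5,8-hexahydroazulen-4(8aH)-one (cis-fused; 2β-OPMB; 4α-OH; 10α-OH)
Conditions: second-generation Grubbs catalyst (5 mol%), CH2Cl2, 40 °C
Reagents that add atoms: none
Why: Ring-closing metathesis between the 1,1-disubstituted and the monosubstituted alkene closes the seven-membered ring with the trisubstituted C8=C9 bond, the cis placement of both chains on the cyclopentane having been fixed in step 8 (the lactol form is equally competent).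

Step 11
Reactants: 21 hydroazulenone
Product: 22 triol (6β-OH; 4α-OH; 10α-OH; 2β-OPMB; 8-ene)
Conditions: Me4NBH(OAc)3 (5 equiv), MeCN–AcOH 1:1, −30 °C
Reagents that add atoms: none
Why: Evans–Saksena hydroxyl-directed reduction, in which the borohydride exchanges onto the C4 hydroxyl and delivers hydride through a six-membered transition state to the α face of the C6 ketone, giving the 1,3-anti diol and hence the 6β-alcohol.

Step 12
Reactants: 22 triol
Product: 23 8α,9α-epoxy triol
Conditions: VO(acac)2 (5 mol%), t-BuOOH (1.2 equiv), CH2Cl2, 0 °C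
Reagents that add atoms: tert-butyl hydroperoxide, CC(C)(C)OO
Why: Hydroxyl-directed epoxidation in which the allylic C10 hydroxyl binds vanadium and delivers oxygen to the same (α) face of C8=C9, as is typical for cycloheptenols, while delivery from the homoallylic 6β-hydroxyl is much slower.

Step 13
Reactants: 23 epoxy triol; 24 tiglic acid
Product: 26 6β,10α-bis(tigloyloxy) 2β-PMB ether, via mixed anhydride 25 (not isolated)
Conditions: 24 (4 equiv), 2,4,6-trichlorobenzoyl chloride, Et3N, toluene, rt; then 23, DMAP, 40 °C
Reagents that add atoms: none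
Why: Yamaguchi esterification through the mixed anhydride acylates the two secondary hydroxyls at C6 and C10, leaves the tertiary C4 hydroxyl, and does not isomerise the (E)-2-methylbut-2-enoyl group.

Step 14
Reactants: 26 PMB ether
Product: 27 target CNP0265715.1
Conditions: DDQ, CH2Cl2–pH 7 buffer, 0 °C
Reagents that add atoms: none
Why: Oxidative cleavage of the p-methoxybenzyl ether with DDQ is compatible with the epoxide, the unsaturated esters and the free alcohols and liberates the 2β-hydroxyl.

## Compound list

1 | 4-methoxybenzyl alcohol | COc1ccc(CO)cc1 | starting material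
2 | trichloroethylene | ClC=C(Cl)Cl | starting material
3 | (E)-1,2-dichlorovinyl 4-methoxybenzyl ether | COc1ccc(CO/C(Cl)=C\Cl)cc1 | intermediate
4 | lithium 2-[(4-methoxybenzyl)oxy]ethynide | [Li]C#COCc1ccc(OC)cc1 | intermediate
5 | 4-methoxybenzyl prop-1-ynyl ether | CC#COCc1ccc(OC)cc1 | intermediate
6 | (Z)-tributyl{1-[(4-methoxybenzyl)oxy]prop-1-en-2-yl}stannane | CCCC[Sn](CCCC)(CCCC)/C(C)=C\OCc1ccc(OC)cc1 | intermediate
7 | acrolein | C=CC=O | starting material
8 | {1-[(4-methoxybenzyl)oxy]prop-1-en-2-yl}lithium, lithium cis to oxygen | [Li]/C(C)=C\OCc1ccc(OC)cc1 | intermediate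
9 | racemic (Z)-1-[(4-methoxybenzyl)oxy]-2-methylpenta-1,4-dien-3-ol | C=CC(O)/C(C)=C\OCc1ccc(OC)cc1 | intermediate
10 | (3S,1Z)-1-[(4-methoxybenzyl)oxy]-2-methylpenta-1,4-dien-3-ol | C=C[C@H](O)/C(C)=C\OCc1ccc(OC)cc1 | intermediate
11 | bromoacetate of 10 | C=C[C@H](OC(=O)CBr)/C(C)=C\OCc1ccc(OC)cc1 | intermediate
12 | diazoacetate of 10 | C=C[C@H](OC(=O)C=[N+]=[N-])/C(C)=C\OCc1ccc(OC)cc1 | intermediate
13 | 6-endo-[(4-methoxybenzyl)oxy]-5-methyl-4-exo-vinyl-3-oxabicyclo[3.1.0]hexan-2-one (vinyl cis to the methyl group) | O=C1O[C@@H](C=C)[C@]2(C)[C@H](OCc3ccc(OC)cc3)[C@H]12 | intermediate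
14 | 3-methylbutan-2-one | CC(=O)C(C)C | starting material
15 | lithium 3-methylbut-1-en-2-olate | C=C(O[Li])C(C)C | intermediate
16 | 3-methyl-2-(trimethylsilyloxy)but-1-ene | C=C(O[Si](C)(C)C)C(C)C | intermediate
17 | trimethylsilyl ether of 18 at the C4 oxygen | O=C1O[C@@H](C=C)[C@@]2(C)[C@@H]1[C@](O[Si](C)(C)C)(C(C)C)C[C@@H]2OCc3ccc(OC)cc3 | intermediate
18 | 6-hydroxy-6-isopropyl-4-[(4-methoxybenzyl)oxy]-3a-methyl-3-vinylhexahydro-1H-cyclopenta[c]furan-1-one (2β-OPMB; 4α-OH; 5β-H; 10β-vinyl) | O=C1O[C@@H](C=C)[C@@]2(C)[C@@H]1[C@](O)(C(C)C)C[C@@H]2OCc3ccc(OC)cc3 | intermediate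
19 | 2-methylallylmagnesium chloride | C=C(C)C[Mg]Cl | starting material
20 | 1-[2-hydroxy-2-isopropyl-5-(1-hydroxyprop-2-enyl)-4-[(4-methoxybenzyl)oxy]-5-methylcyclopentyl]-3-methylbut-3-en-1-one (2β-OPMB; 4α-OH; 5β-H; 10α-OH) | C=C(C)CC(=O)[C@H]1[C@](O)(C(C)C)C[C@H](OCc2ccc(OC)cc2)[C@@]1(C)[C@@H](O)C=C | intermediate
21 | cis-fused 3,8-dihydroxy-3-isopropyl-1-[(4-methoxybenzyl)oxy]-6,8a-dimethyl-1,2,3,3a,5,8-hexahydroazulen-4(8aH)-one | O=C1CC(C)=C[C@H](O)[C@@]2(C)[C@@H]1[C@](O)(C(C)C)C[C@@H]2OCc3ccc(OC)cc3 | intermediate
22 | 4α,6β,10α-trihydroxy-2β-[(4-methoxybenzyl)oxy]-cis-dauc-8-ene | O[C@H]1CC(C)=C[C@H](O)[C@@]2(C)[C@@H]1[C@](O)(C(C)C)C[C@@H]2OCc3ccc(OC)cc3 | intermediate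
23 | 8α,9α-epoxy-4α,6β,10α-trihydroxy-2β-[(4-methoxybenzyl)oxy]-cis-daucane | O[C@H]1C[C@]2(C)O[C@@H]2[C@H](O)[C@@]2(C)[C@@H]1[C@](O)(C(C)C)C[C@@H]2OCc3ccc(OC)cc3 | intermediate
24 | tiglic acid, (E)-2-methylbut-2-enoic acid | C/C=C(\C)C(=O)O | starting material
25 | (E)-2-methylbut-2-enoic 2,4,6-trichlorobenzoic anhydride | C/C=C(\C)C(=O)OC(=O)c1c(Cl)cc(Cl)cc1Cl | intermediate
26 | 2β-O-(4-methoxybenzyl) ether of the target | C/C=C(\C)C(=O)O[C@H]1C[C@]2(C)O[C@@H]2[C@H](OC(=O)/C(C)=C/C)[C@@]2(C)[C@@H]1[C@](O)(C(C)C)C[C@@H]2OCc3ccc(OC)cc3 | intermediate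
27 | CNP0265715.1, 8α,9α-epoxy-2β,4α-dihydroxy-6β,10α-bis(tigloyloxy)-cis-daucane | C/C=C(\C)C(=O)O[C@H]1C[C@]2(C)O[C@@H]2[C@H](OC(=O)/C(C)=C/C)[C@@]2(C)[C@@H]1[C@](O)(C(C)C)C[C@@H]2O | target

## Step count and risks

Total step count: 14. Longest linear sequence: 13 (steps 1–6 and 8–14; step 7 is a one-step branch).

Steps most likely to fail:

1. Step 8. Process: poor facial selectivity when the enol silane adds to the oxocarbenium carbon C2, so that the 2-epimer accompanies 18, possibly with partial loss of the PMB group under the Lewis acid. Fallback, from 13 and back at 18: the cycloaddition is run for constitution only and gives 18 mixed with its 2-epimer F1. DDQ in wet dichloromethane cleaves both PMB ethers, F1 giving the 2α,4α-diol F2 and 18 giving the 2β,4α-diol F4. Dess–Martin periodinane with NaHCO3 oxidises both secondary alcohols to the single 2-ketone F3, the tertiary C4 hydroxyl being inert. Evans–Saksena reduction with Me4NBH(OAc)3, directed by the C4 hydroxyl, should return only the trans-1,3-diol F4. 4-Methoxybenzyl trichloroacetimidate with catalytic La(OTf)3 etherifies its secondary hydroxyl to give 18. C2 is then set by hydroxyl-directed hydride delivery and not by the C–C bond formation.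

2. Step 6. Process: competition of the terminal vinyl group with the hindered enol ether for the carbenoid, and with it erosion of the exo/endo control at C10. Fallback, from 6 and 7 and back at 13: acrolein 7 is brominated (Br2, CH2Cl2, −78 °C) to 2,3-dibromopropanal F5, not isolated, and Et3N gives 2-bromoacrolein F6. Vinyllithium 8, made from 6 as in step 3, adds to F6 to give the racemic bromo carbinol F7. The lipase resolution of step 4 gives the (3R)-alcohol F8, which has the spatial arrangement of 10. The protocol of step 5 gives diazoacetate F10 through bromoacetate F9. Cyclopropanation as in step 6, now with the second alkene deactivated toward the electrophilic carbenoid by bromine, gives the 1-bromovinyl lactone F11. Bu3SnH with AIBN in benzene at 80 °C replaces bromine by hydrogen and gives 13.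

3. Step 2. Process: stannyl radical addition at the wrong alkyne carbon, loss of the cis geometry through reversible stannyl radical addition, or thermal rearrangement of the ynol ether. Fallback, from 1 and back at 8: NaH and allyl bromide give allyl 4-methoxybenzyl ether F12. KOtBu in DMSO isomerises it to the (Z)-prop-1-enyl ether F13. Bromine at −78 °C gives the anti dibromide F14, not isolated, and DBU effects anti elimination through the labile α-bromo ether to give the (Z)-2-bromo enol ether F15. t-BuLi (2 equiv, Et2O, −78 °C) gives 8, which continues in step 3.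

Further compounds

F1 | step 8 | 2-epimer of 18 (2α-PMB ether) | O=C1O[C@@H](C=C)[C@@]2(C)[C@@H]1[C@](O)(C(C)C)C[C@H]2OCc3ccc(OC)cc3
F2 | step 8 | 2α,4α-diol lactone | O=C1O[C@@H](C=C)[C@@]2(C)[C@@H]1[C@](O)(C(C)C)C[C@H]2O
F3 | step 8 | 2-oxo-4α-hydroxy lactone | O=C1O[C@@H](C=C)[C@@]2(C)[C@@H]1[C@](O)(C(C)C)CC2=O
F4 | step 8 | 2β,4α-diol lactone | O=C1O[C@@H](C=C)[C@@]2(C)[C@@H]1[C@](O)(C(C)C)C[C@@H]2O
F5 | step 6 | racemic 2,3-dibromopropanal | BrCC(Br)C=O
F6 | step 6 | 2-bromoacrolein | C=C(Br)C=O
F7 | step 6 | racemic (Z)-4-bromo-1-[(4-methoxybenzyl)oxy]-2-methylpenta-1,4-dien-3-ol | C=C(Br)C(O)/C(C)=C\OCc1ccc(OC)cc1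
F8 | step 6 | (3R,1Z)-4-bromo-1-[(4-methoxybenzyl)oxy]-2-methylpenta-1,4-dien-3-ol | C=C(Br)[C@H](O)/C(C)=C\OCc1ccc(OC)cc1
F9 | step 6 | bromoacetate of F8 | C=C(Br)[C@H](OC(=O)CBr)/C(C)=C\OCc1ccc(OC)cc1
F10 | step 6 | diazoacetate of F8 | C=C(Br)[C@H](OC(=O)C=[N+]=[N-])/C(C)=C\OCc1ccc(OC)cc1
F11 | step 6 | 4-exo-(1-bromovinyl) analogue of 13 | O=C1O[C@@H](C(Br)=C)[C@]2(C)[C@H](OCc3ccc(OC)cc3)[C@H]12
F12 | step 2 | allyl 4-methoxybenzyl ether | C=CCOCc1ccc(OC)cc1
F13 | step 2 | (Z)-4-methoxybenzyl prop-1-enyl ether | C/C=C\OCc1ccc(OC)cc1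
F14 | step 2 | racemic (1R*,2S*)-1,2-dibromopropyl 4-methoxybenzyl ether, one enantiomer drawn | COc1ccc(CO[C@@H](Br)[C@@H](C)Br)cc1
F15 | step 2 | (Z)-2-bromo-1-[(4-methoxybenzyl)oxy]prop-1-ene | Br/C(C)=C\OCc1ccc(OC)cc1
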